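**Strategy**

Ring C (O1–C2–C3–C4–C4a–C8a) is a benzo-fused 2,3-dihydropyran-4-one, the retron of an aldehyde oxa-[4+2] annulation. The C=O of a ring B aldehyde is spliced across C3 and C8a of a ring A aryl methyl ketone whose C8a carries fluorine ortho to the C4 carbonyl. In one flask a catalytic enantioselective Mukaiyama aldol addition forms C2–C3 and sets (2S); fluoride then frees the aldolate oxygen, which displaces the fluorine at C8a (SNAr) and becomes O1. The precursors are the enol silane of a 6-fluoro-2,4-bis(MOM-oxy)-3-prenylacetophenone and 2,4-bis(MOM-oxy)-5-prenylbenzaldehyde; the open-chain silyl aldol is never isolated. Acid then removes the four acetals.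

Key step: step 7

Remarks on the chemistry:
- MOM = methoxymethyl; prenyl = 3-methylbut-2-en-1-yl; atom and ring labels follow flavanone numbering.
- The target is (2S); the (S) carbinol of the aldol stage needs attack on the Si face of the aldehyde.
- The facial sense of the oxazaborolidinone in step 7 is assumed from the usual model for this catalyst class (nucleophile anti to the indole stacked on the bound aldehyde). If the first run shows the opposite sense, the L-tryptophan-derived antipode is used with nothing else changed.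
- Compounds 1 and 10 and tributyl(prenyl)stannane are taken as commercially available.

**Route**

Step 1
Reactants: 1 5-fluorobenzene-1,3-diol
Product: 2 1-fluoro-3,5-bis(methoxymethoxy)benzene
Conditions: NaH, MOMCl, DMF, 0 °C → rt
Reagents that add atoms: chloromethyl methyl ether, COCCl
Why: Williamson-type O-alkylation of both sodium phenoxides with the reactive α-chloro ether should give the bis-acetal, which tolerates organolithiums and later directs metalation.

Step 2
Reactants: 2 1-fluoro-3,5-bis(methoxymethoxy)benzene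
Product: 4 5-fluoro-1,3-bis(methoxymethoxy)-2-(3-methylbut-2-en-1-yl)benzene, via aryllithium 3 (not isolated)
Conditions: n-BuLi, TMEDA, THF, −78 → −40 °C; then prenyl bromide, −78 °C → rt
Reagents that add atoms: prenyl bromide (1-bromo-3-methylbut-2-ene), CC(C)=CCBr
Why: Directed ortho-metalation should occur at the one C–H flanked by two chelating OMOM groups, where lithium sits meta to fluorine and cannot lose LiF, and SN2 alkylation of aryllithium 3 at the primary carbon of prenyl bromide then gives the linear prenyl arene.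

Step 3
Reactants: 4 5-fluoro-1,3-bis(methoxymethoxy)-2-(3-methylbut-2-en-1-yl)benzene
Product: 7 1-[6-fluoro-2,4-bis(methoxymethoxy)-3-(3-methylbut-2-en-1-yl)phenyl]ethan-1-one, via aryllithium 5 (not isolated), via lithium hemiaminal alkoxide 6 (not isolated)
Conditions: n-BuLi, THF, −78 °C; then MeC(O)N(OMe)Me, −78 → 0 °C; aq. NH4Cl
Reagents that add atoms: N-methoxy-N-methylacetamide, CC(=O)N(C)OC
Why: The two remaining ring hydrogens are equivalent and each lies between fluorine and OMOM, so a second directed ortho-metalation at −78 °C (cold enough to prevent aryne formation) is unambiguous, and Weinreb amide acylation stops at the chelated tetrahedral adduct 6, which releases the methyl ketone only on work-up.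

Step 4
Reactants: 7 1-[6-fluoro-2,4-bis(methoxymethoxy)-3-(3-methylbut-2-en-1-yl)phenyl]ethan-1-one
Product: 9 {1-[6-fluoro-2,4-bis(methoxymethoxy)-3-(3-methylbut-2-en-1-yl)phenyl]ethenyl}oxy(trimethyl)silane, via lithium enolate 8 (not isolated)
Conditions: LDA, THF, −78 °C; TMSCl, −78 → 0 °C; pentane, filtration, used crude
Reagents that add atoms: chlorotrimethylsilane, C[Si](C)(C)Cl
Why: Kinetic deprotonation of the only enolisable position by LDA and O-silylation of the lithium enolate (silyl enol ether formation) should give the Mukaiyama donor after a non-aqueous work-up.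

Step 5
Reactants: 10 5-bromo-2,4-dihydroxybenzaldehyde
Product: 11 5-bromo-2,4-bis(methoxymethoxy)benzaldehyde
Conditions: NaH, MOMCl, DMF, 0 °C → rt
Reagents that add atoms: chloromethyl methyl ether, COCCl
Why: Williamson-type O-alkylation, in which irreversible deprotonation by NaH also frees the hydrogen-bonded 2-OH, should protect both phenols as base-stable acetals.

Step 6
Reactants: 11 5-bromo-2,4-bis(methoxymethoxy)benzaldehyde
Product: 12 2,4-bis(methoxymethoxy)-5-(3-methylbut-2-en-1-yl)benzaldehyde
Conditions: Bu3Sn(prenyl), Pd(PPh3)4 (5 mol%), DMF, 95 °C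
Reagents that add atoms: tributyl(3-methylbut-2-en-1-yl)stannane, CCCC[Sn](CCCC)(CCCC)CC=C(C)C
Why: Stille coupling (oxidative addition of C–Br to zerovalent palladium, transmetalation from tin, reductive elimination at the unsubstituted allyl terminus) should give the linear prenyl arene while aldehyde and acetals stay untouched.

Step 7
Reactants: 9 {1-[6-fluoro-2,4-bis(methoxymethoxy)-3-(3-methylbut-2-en-1-yl)phenyl]ethenyl}oxy(trimethyl)silane; 12 2,4-bis(methoxymethoxy)-5-(3-methylbut-2-en-1-yl)benzaldehyde
Product: 15 (2S)-2-[2,4-bis(methoxymethoxy)-5-(3-methylbut-2-en-1-yl)phenyl]-5,7-bis(methoxymethoxy)-6-(3-methylbut-2-en-1-yl)-2,3-dihydro-4H-chromen-4-one, via silyl aldol ether 13 (not isolated), via caesium alkoxide 14 (not isolated)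
Conditions: (R)-2-butyl-4-(1H-indol-3-ylmethyl)-3-tosyl-1,3,2-oxazaborolidin-5-one (20 mol%), EtCN, −78 °C; then CsF, DMF, −40 → 0 °C; pH 7 buffer
Reagents that add atoms: none
Why: The chiral boron Lewis acid binds the aldehyde C=O of 12 and enol silane 9 adds through an open Mukaiyama transition state to the exposed Si face, which forms C3–C2, sets C2 as (S) under catalyst control and passes the silyl group to the aldolate oxygen (13); fluoride then unmasks alkoxide 14, whose oxygen (the former aldehyde oxygen) attacks C8a and expels fluoride by addition–elimination, the released fluoride carrying the desilylation on. The closest known reaction types are the oxazaborolidinone-catalysed Mukaiyama aldol/dihydropyranone annulation of aldehydes with siloxydienes and the fluoride-relayed O-arylation of silyl ethers by carbonyl-activated aryl fluorides, here telescoped into a formal oxa-[4+2] annulation. Ring C closes in a 6-endo-trig sense onto the C8a=C4a–C4=O vinylogous acyl fluoride unit, with the Meisenheimer charge held by the C4 carbonyl. C2 is not touched in the second stage, so its configuration should carry over unchanged. The step needs ring closure to outrun retro-aldol cleavage of 14 (the alkoxide itself cannot eliminate, oxide being no leaving group) and base-induced ring opening of 15. This is secured by the ortho-carbonyl activation with both ring A acetal oxygens meta to C8a, the six-membered geometry, the low standing alkoxide concentration, a temperature at or below 0 °C and a prompt neutral quench.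

Step 8
Reactants: 15 (2S)-2-[2,4-bis(methoxymethoxy)-5-(3-methylbut-2-en-1-yl)phenyl]-5,7-bis(methoxymethoxy)-6-(3-methylbut-2-en-1-yl)-2,3-dihydro-4H-chromen-4-one
Product: 16 (2S)-2-[2,4-dihydroxy-5-(3-methylbut-2-en-1-yl)phenyl]-5,7-dihydroxy-6-(3-methylbut-2-en-1-yl)-2,3-dihydro-4H-chromen-4-one (CNP0320454.1)
Conditions: HCl (3 M aq.), MeOH, rt → 40 °C, monitored
Reagents that add atoms: none
Why: Acid-catalysed acetal solvolysis (transacetalisation to methanol) should release the four phenols as dimethoxymethane, under conditions mild enough that the prenyl groups are not expected to cyclise onto neighbouring phenols and the benzylic C2–O1 bond is not ionised.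

**Compound list**

1 | 5-fluorobenzene-1,3-diol (5-fluororesorcinol) | Oc1cc(O)cc(F)c1 | starting material
2 | 1-fluoro-3,5-bis(methoxymethoxy)benzene | COCOc1cc(F)cc(OCOC)c1 | intermediate
3 | [4-fluoro-2,6-bis(methoxymethoxy)phenyl]lithium | [Li]c1c(OCOC)cc(F)cc1OCOC | intermediate
4 | 5-fluoro-1,3-bis(methoxymethoxy)-2-(3-methylbut-2-en-1-yl)benzene | COCOc1cc(F)cc(OCOC)c1CC=C(C)C | intermediate
5 | [6-fluoro-2,4-bis(methoxymethoxy)-3-(3-methylbut-2-en-1-yl)phenyl]lithium | [Li]c1c(F)cc(OCOC)c(CC=C(C)C)c1OCOC | intermediate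
6 | lithium 1-[6-fluoro-2,4-bis(methoxymethoxy)-3-(3-methylbut-2-en-1-yl)phenyl]-1-[methoxy(methyl)amino]ethan-1-olate | CC([O-])(N(C)OC)c1c(F)cc(OCOC)c(CC=C(C)C)c1OCOC.[Li+] | intermediate
7 | 1-[6-fluoro-2,4-bis(methoxymethoxy)-3-(3-methylbut-2-en-1-yl)phenyl]ethan-1-one | CC(=O)c1c(F)cc(OCOC)c(CC=C(C)C)c1OCOC | intermediate
8 | lithium 1-[6-fluoro-2,4-bis(methoxymethoxy)-3-(3-methylbut-2-en-1-yl)phenyl]ethen-1-olate | C=C([O-])c1c(F)cc(OCOC)c(CC=C(C)C)c1OCOC.[Li+] | intermediate
9 | {1-[6-fluoro-2,4-bis(methoxymethoxy)-3-(3-methylbut-2-en-1-yl)phenyl]ethenyl}oxy(trimethyl)silane | C=C(O[Si](C)(C)C)c1c(F)cc(OCOC)c(CC=C(C)C)c1OCOC | intermediate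
10 | 5-bromo-2,4-dihydroxybenzaldehyde | O=Cc1cc(Br)c(O)cc1O | starting material
11 | 5-bromo-2,4-bis(methoxymethoxy)benzaldehyde | O=Cc1cc(Br)c(OCOC)cc1OCOC | intermediate
12 | 2,4-bis(methoxymethoxy)-5-(3-methylbut-2-en-1-yl)benzaldehyde | O=Cc1cc(CC=C(C)C)c(OCOC)cc1OCOC | intermediate
13 | (3S)-3-[2,4-bis(methoxymethoxy)-5-(3-methylbut-2-en-1-yl)phenyl]-1-[6-fluoro-2,4-bis(methoxymethoxy)-3-(3-methylbut-2-en-1-yl)phenyl]-3-[(trimethylsilyl)oxy]propan-1-one | CC(C)=CCc1cc([C@@H](O[Si](C)(C)C)CC(=O)c2c(F)cc(OCOC)c(CC=C(C)C)c2OCOC)c(OCOC)cc1OCOC | intermediate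
14 | caesium (1S)-1-[2,4-bis(methoxymethoxy)-5-(3-methylbut-2-en-1-yl)phenyl]-3-[6-fluoro-2,4-bis(methoxymethoxy)-3-(3-methylbut-2-en-1-yl)phenyl]-3-oxopropan-1-olate | CC(C)=CCc1cc([C@@H]([O-])CC(=O)c2c(F)cc(OCOC)c(CC=C(C)C)c2OCOC)c(OCOC)cc1OCOC.[Cs+] | intermediate
15 | (2S)-2-[2,4-bis(methoxymethoxy)-5-(3-methylbut-2-en-1-yl)phenyl]-5,7-bis(methoxymethoxy)-6-(3-methylbut-2-en-1-yl)-2,3-dihydro-4H-chromen-4-one | CC(C)=CCc1cc([C@@H]2CC(=O)c3c(cc(OCOC)c(CC=C(C)C)c3OCOC)O2)c(OCOC)cc1OCOC | intermediate
16 | (2S)-2-[2,4-dihydroxy-5-(3-methylbut-2-en-1-yl)phenyl]-5,7-dihydroxy-6-(3-methylbut-2-en-1-yl)-2,3-dihydro-4H-chromen-4-one (CNP0320454.1) | CC(C)=CCc1cc([C@@H]2CC(=O)c3c(cc(O)c(CC=C(C)C)c3O)O2)c(O)cc1O | target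

**Step count and risks**

Total step count: 8. Longest linear sequence: 6 (steps 1, 2, 3, 4, 7, 8).

Steps most likely to fail:

1. Step 7. What may go wrong: retro-aldol cleavage of the alkoxide before ring closure, which loses material and erodes enantiopurity on recombination; insufficient facial control in the aldol stage with an electron-rich, ortho-substituted aldehyde; base-induced opening of ring C of the product. Fallback, setting out from 7 and 12 and returning at 15: Claisen–Schmidt condensation (KOH, EtOH, rt) should give (2E)-3-[2,4-bis(methoxymethoxy)-5-prenylphenyl]-1-[6-fluoro-2,4-bis(methoxymethoxy)-3-prenylphenyl]prop-2-en-1-one F1. Copper-catalysed enantioselective conjugate borylation (CuCl, NaOt-Bu, a Josiphos-type ferrocenyl bisphosphine in the enantiomer that gives (S), B2pin2, MeOH, THF) should give the (3S)-3-(4,4,5,5-tetramethyl-1,3,2-dioxaborolan-2-yl) ketone F2. Oxidation with NaBO3·4H2O (THF/H2O), with retention at carbon, gives the (3S)-3-hydroxy ketone F3. Its lithium alkoxide (LiHMDS, THF/DMPU, −40 → 0 °C), a tighter and less retro-aldol-prone aldolate, closes ring C by SNAr to 15. This gives up the one-flask annulation but sets C2 by a different, reagent-tolerant reaction.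

2. Step 2. What may go wrong: competing lithiation at the C–H between fluorine and OMOM (wrong regiochemistry, and aryne formation by loss of LiF on warming). Fallback, setting out from 1 and returning at 7 (it replaces steps 1–3 by electrophilic substitution): Friedel–Crafts-type acetylation of 1 (AcOH, BF3·OEt2, 90 °C), para to one hydroxyl and ortho to fluorine, should give 1-(2-fluoro-4,6-dihydroxyphenyl)ethan-1-one F4. C-prenylation of its phenoxide at the doubly activated carbon between the two hydroxyls (prenyl bromide, aq. KOH, 0 °C) gives 1-[6-fluoro-2,4-dihydroxy-3-(3-methylbut-2-en-1-yl)phenyl]ethan-1-one F5. Bis-protection (NaH, MOMCl, DMF) then gives 7.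

3. Step 8. What may go wrong: acid-promoted cyclisation of a prenyl group onto an adjacent free phenol, or ionisation of the benzylic C2–O1 bond with loss of configuration, before all four acetals are cleaved. Fallback, setting out from 15 and returning at 16: exchange of the acetals for silyl groups under buffered, non-protic conditions (TMSOTf, 2,2′-bipyridyl, MeCN, 0 °C) should give (2S)-2-[2,4-bis(trimethylsilyloxy)-5-prenylphenyl]-5,7-bis(trimethylsilyloxy)-6-prenyl-2,3-dihydro-4H-chromen-4-one F6. Neutral hydrolysis (H2O, pH 7 buffer, rt) then gives 16.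

**Further compounds**

F1 | step 7 | (2E)-3-[2,4-bis(methoxymethoxy)-5-(3-methylbut-2-en-1-yl)phenyl]-1-[6-fluoro-2,4-bis(methoxymethoxy)-3-(3-methylbut-2-en-1-yl)phenyl]prop-2-en-1-one | CC(C)=CCc1cc(/C=C/C(=O)c2c(F)cc(OCOC)c(CC=C(C)C)c2OCOC)c(OCOC)cc1OCOC
F2 | step 7 | (3S)-3-[2,4-bis(methoxymethoxy)-5-(3-methylbut-2-en-1-yl)phenyl]-1-[6-fluoro-2,4-bis(methoxymethoxy)-3-(3-methylbut-2-en-1-yl)phenyl]-3-(4,4,5,5-tetramethyl-1,3,2-dioxaborolan-2-yl)propan-1-one | CC(C)=CCc1cc([C@@H](B3OC(C)(C)C(C)(C)O3)CC(=O)c2c(F)cc(OCOC)c(CC=C(C)C)c2OCOC)c(OCOC)cc1OCOC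
F3 | step 7 | (3S)-3-[2,4-bis(methoxymethoxy)-5-(3-methylbut-2-en-1-yl)phenyl]-1-[6-fluoro-2,4-bis(methoxymethoxy)-3-(3-methylbut-2-en-1-yl)phenyl]-3-hydroxypropan-1-one | CC(C)=CCc1cc([C@@H](O)CC(=O)c2c(F)cc(OCOC)c(CC=C(C)C)c2OCOC)c(OCOC)cc1OCOC
F4 | step 2 | 1-(2-fluoro-4,6-dihydroxyphenyl)ethan-1-one | CC(=O)c1c(O)cc(O)cc1F
F5 | step 2 | 1-[6-fluoro-2,4-dihydroxy-3-(3-methylbut-2-en-1-yl)phenyl]ethan-1-one | CC(=O)c1c(F)cc(O)c(CC=C(C)C)c1O
F6 | step 8 | (2S)-2-[2,4-bis(trimethylsilyloxy)-5-(3-methylbut-2-en-1-yl)phenyl]-5,7-bis(trimethylsilyloxy)-6-(3-methylbut-2-en-1-yl)-2,3-dihydro-4H-chromen-4-one | CC(C)=CCc1cc([C@@H]2CC(=O)c3c(cc(O[Si](C)(C)C)c(CC=C(C)C)c3O[Si](C)(C)C)O2)c(O[Si](C)(C)C)cc1O[Si](C)(C)C
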